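**Plan**

- Feature: the five-membered ring C8–C14–C13–C16–C15 is a 2,4-disubstituted cyclopent-2-enone (C15=O, C8=C14, stereocentre C13). It spans the 1,3-related atoms C8 and C13 of the ten-membered ring (C8, C14, C13, C12, C11, C9, C10, C5, C6, C7), which is the pattern a 3-acyloxy-1,4-enyne gives on Rautenstrauch rearrangement.
- Retrosynthesis: C16=C17 (α-methylenation) and the acetate come off first; C13–C16 is cut to a ten-membered (E)-enynyl pivalate; C8–C15 is cut to an E-enone and an acetylide. The ten-membered ring is traced back, by re-joining C8–C9, to a tricyclic C8=C9 alkene, then to an anisole, a polyene and a benzyl–geranyl bond.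
- Forward: chain coupling; rings B and A close in one cyclization onto the arene (ring C); Birch reduction; ozonolysis opens the ten-membered ring; enone; alkynylation; the cyclopentenone bridge closes as the last ring; then C17 and the acetate.
- Stereochemistry: C5 and C10 from the enantioselective cyclization; C7 from hydride reduction of the benzylic ketone in the rigid tricycle; C8 from Felkin–Anh addition next to C7; C13 by transfer from C8 in the gold step; the E alkene from a syn elimination in the ten-membered ring.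

Key step: step 11

Numbering: ring positions C1–C14 as in podocarpane and kaurane (C5 and C10 ring-A fusion, C7 the oxygenated carbon, C8–C9 the bond that is cleaved); C15 and C16 are the acetylide carbons, C17 the methylene carbon.
Assumption: in step 2 the antipode of the chiral acid is taken that gives the 5R,10R series.
Remark: C13 in 11, 12 and 13 is a mixture of epimers, which is harmless because C13 becomes trigonal in step 9.

**Route**

Step 1
Reactants: 1 geranyl chloride, 2 3-methoxybenzyl chloride
Product: 4 1-[(3E)-4,8-dimethylnona-3,7-dien-1-yl]-3-methoxybenzene, via Grignard reagent 3 (not isolated)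
Conditions: Mg, THF (from 2); then 1, Li2CuCl4 (cat.), THF, −10 → 20 °C
Reagents that add atoms: none
Why: Copper-catalysed Grignard–allyl chloride cross-coupling: the benzylic Grignard reagent made in the flask displaces the primary allylic chloride at its α-carbon, so the E-trisubstituted alkene is kept and no stereocentre is formed.

Step 2
Reactants: 4 1-[(3E)-4,8-dimethylnona-3,7-dien-1-yl]-3-methoxybenzene
Product: 5 (5R,10R)-13-methoxypodocarpa-8,11,13-triene
Conditions: 3,3′-dichloro-BINOL·SbCl5 (chiral proton acid), CH2Cl2, −78 °C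
Reagents that add atoms: none
Why: Enantioselective proton-initiated polyene cyclization by a chiral Brønsted acid–Lewis acid complex: the E-alkene folds chair–chair, which fixes the trans ring fusion (H5 anti to the C10 methyl), the arene closes para to the methoxy group, and the chiral proton donor selects the alkene face that gives 5R,10R.

Step 3
Reactants: 5 (5R,10R)-13-methoxypodocarpa-8,11,13-triene
Product: 6 (5R,10R)-13-methoxypodocarpa-8,11,13-trien-7-one
Conditions: CrO3, AcOH/H2O, 20 °C
Reagents that add atoms: chromium trioxide, O=[Cr](=O)=O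
Why: Chromic acid oxidation of the benzylic methylene: C7 is the only benzylic C–H position because C10 is quaternary, as in the oxidation of podocarpatriene and dehydroabietane ethers to their 7-ketones.

Step 4
Reactants: 6 (5R,10R)-13-methoxypodocarpa-8,11,13-trien-7-one
Product: 7 (5R,7R,10R)-13-methoxypodocarpa-8,11,13-trien-7-ol
Conditions: NaBH4, MeOH, 0 °C
Reagents that add atoms: none
Why: Borohydride reduction of the aryl ketone in the rigid trans-fused tricycle: hydride should arrive axially on the face anti to the C10 methyl and give the equatorial 7R alcohol.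

Step 5
Reactants: 7 (5R,7R,10R)-13-methoxypodocarpa-8,11,13-trien-7-ol
Product: 9 (5R,7R,10R)-7-hydroxypodocarp-8-en-13-one, via methyl enol ether 8 (not isolated)
Conditions: n-BuLi, THF, −78 °C; Li, NH3 (l), t-BuOH, −78 → −33 °C; then (CO2H)2, MeOH/H2O, 20 °C
Reagents that add atoms: water, O
Why: Birch reduction of the anisole ring with the benzylic hydroxyl carried as its lithium alkoxide, so that the C7–O bond bears a non-leaving oxide and is not hydrogenolysed; protonation ortho and meta to the methoxy group leaves the tetrasubstituted C8=C9 alkene, as with estrone methyl ether, and oxalic acid hydrolyses the enol ether to the unconjugated ketone.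

Step 6
Reactants: 9 (5R,7R,10R)-7-hydroxypodocarp-8-en-13-one
Product: 10 (5R,7R,10R)-7-(tert-butyldimethylsilyloxy)podocarp-8-en-13-one
Conditions: TBSCl, imidazole, CH2Cl2, 0 → 20 °C
Reagents that add atoms: tert-butyldimethylsilyl chloride, CC(C)(C)[Si](C)(C)Cl
Why: Standard silylation of the secondary allylic alcohol; the bulky, non-chelating silyl ether is what the Felkin–Anh addition of step 10 needs.

Step 7
Reactants: 10 (5R,7R,10R)-7-(tert-butyldimethylsilyloxy)podocarp-8-en-13-one
Product: 11 (5R,7R,10R)-7-(tert-butyldimethylsilyloxy)podocarp-8-en-13-ol (C13 epimers)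
Conditions: NaBH4, MeOH, 0 °C
Reagents that add atoms: none
Why: Borohydride reduction of the isolated ketone without migration of the C8=C9 alkene; both C13 epimers are used because C13 becomes trigonal in step 9.

Step 8
Reactants: 11 (5R,7R,10R)-7-(tert-butyldimethylsilyloxy)podocarp-8-en-13-ol (C13 epimers)
Product: 12 (5R,7R,10R)-7-(tert-butyldimethylsilyloxy)-13-(phenylthio)podocarp-8-ene (C13 epimers)
Conditions: PhSSPh, PBu3, pyridine, 20 → 50 °C
Reagents that add atoms: diphenyl disulfide, c1ccc(cc1)SSc1ccccc1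
Why: Hata thioetherification: the alcohol is activated as its oxyphosphonium ion and displaced by thiophenolate in an SN2 reaction with inversion, which turns the hydroxyl into the sulfide needed for a syn elimination.

Step 9
Reactants: 12 (5R,7R,10R)-7-(tert-butyldimethylsilyloxy)-13-(phenylthio)podocarp-8-ene (C13 epimers)
Product: 14 (5R,7R,10R,13E)-7-(tert-butyldimethylsilyloxy)-8,9-secopodocarp-13-ene-8,9-dione, via sulfoxide 13 (not isolated)
Conditions: O3 (about 2 equiv), CH2Cl2/MeOH, −78 °C; Me2S, −78 → 20 °C; then CaCO3, PhMe, 80 °C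
Reagents that add atoms: ozone, [O-][O+]=O
Why: Ozonolysis of the tetrasubstituted ring-fusion alkene opens the ten-membered 8,9-dione (the route from Δ9,10-octalin to cyclodecane-1,6-dione) while ozone oxidises the sulfide to the sulfoxide; the thermal sulfoxide syn elimination then removes the acidified C14 hydrogen through a five-membered cyclic transition state that, as in Cope and selenoxide eliminations of cyclodecyl derivatives, should keep the ring bonds anti and give the E-enone.

Step 10
Reactants: 14 (5R,7R,10R,13E)-7-(tert-butyldimethylsilyloxy)-8,9-secopodocarp-13-ene-8,9-dione, 15 ethynylmagnesium bromide, 16 pivaloyl chloride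
Product: 18 (5R,7R,8S,10R,13E)-8-ethynyl-7-(tert-butyldimethylsilyloxy)-9-oxo-8,9-secopodocarp-13-en-8-yl pivalate, via bromomagnesium alkoxide 17 (not isolated)
Conditions: 15, THF, −78 → −40 °C; then 16, DMAP (cat.), −40 → 20 °C
Reagents that add atoms: none
Why: 1,2-Addition of the magnesium acetylide to the enone carbonyl under polar Felkin–Anh control, the nucleophile coming anti to the C7–OSi bond and past H7, should set C8 as S; the C9 ketone next to the quaternary C10 is too hindered to compete, and the tertiary alkoxide is acylated in the same flask.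

Step 11
Reactants: 18 (5R,7R,8S,10R,13E)-8-ethynyl-7-(tert-butyldimethylsilyloxy)-9-oxo-8,9-secopodocarp-13-en-8-yl pivalate
Product: 20 (5R,7R,10R,13R)-7-(tert-butyldimethylsilyloxy)-17-nor-8,9-secokaur-8(14)-ene-9,15-dione, via cyclopentadienyl pivalate 19 (not isolated)
Conditions: Ph3PAuCl (5 mol %), AgSbF6 (5 mol %), wet MeCN, −20 → 20 °C
Reagents that add atoms: none
Why: Proposed new method: cationic monovalent gold activates the terminal alkyne, the pivalate carbonyl oxygen adds to C15 (1,2-acyloxy shift through a dioxolenium ion) and the resulting vinylgold carbon C16 bonds to C13 as the C8–O bond breaks, after which loss of gold gives cyclopentadienyl pivalate 19 and water releases the C15 ketone with the C8=C14 alkene. The closest known reaction is the gold-catalysed Rautenstrauch rearrangement of open-chain and cycloalkenyl 1-ethynyl-2-propenyl pivalates, which transfers chirality from the carbinol carbon; new here is that carbinol carbon and alkene sit in one ten-membered ring. The five-membered ring closes by a pentadienyl-cation-type cyclization (formally 5-endo at the C13=C14 bond) and forms as a two-carbon bridge between C8 and C13, giving the bicyclo[7.2.1] enone whose bridgehead alkene is E within the ten-membered ring. C13 is controlled by C8: C16 attacks the alkene face anti to the leaving C8–O bond, which with the E alkene converts 8S into 13R (13S once C17 is in place). The step needs 1,2- rather than 1,3-acyloxy migration, secured by the terminal alkyne, and closure ahead of hydrogen shifts in 19 that would erode C13, secured by low temperature and wet acetonitrile; the E-cyclodecene can hold C7 anti and C15 syn to C13 about the C8–C14 bond, as the product requires.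

Step 12
Reactants: 20 (5R,7R,10R,13R)-7-(tert-butyldimethylsilyloxy)-17-nor-8,9-secokaur-8(14)-ene-9,15-dione
Product: 24 (5R,7R,10R,13S)-7-(tert-butyldimethylsilyloxy)-8,9-secokaura-8(14),16-diene-9,15-dione, via lithium enolate 21 (not isolated), via Mannich base 22 (not isolated), via ammonium iodide 23 (not isolated)
Conditions: LiN(SiMe3)2 (1.05 equiv), THF, −78 °C; Me2N=CH2+ I−, −78 → 0 °C; MeI, CH2Cl2, 20 °C; NaHCO3 (aq), 20 °C
Reagents that add atoms: dimethylmethyleneammonium iodide, C=[N+](C)C.[I-]
Why: Kinetic α′-deprotonation of the cyclopentenone at C16, Mannich reaction with the iminium salt, N-methylation and E1cB loss of trimethylamine (α-methylenation); the unhindered five-ring ketone should be deprotonated faster than the C9 ketone buried next to C10, and C13 is not touched.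

Step 13
Reactants: 24 (5R,7R,10R,13S)-7-(tert-butyldimethylsilyloxy)-8,9-secokaura-8(14),16-diene-9,15-dione
Product: 25 (5R,7R,10R,13S)-7-hydroxy-8,9-secokaura-8(14),16-diene-9,15-dione
Conditions: HF·pyridine, THF, 0 → 20 °C
Reagents that add atoms: none
Why: Desilylation of the secondary silyl ether with buffered hydrogen fluoride, conditions that should leave the α-methylene ketone and the C13 centre untouched.

Step 14
Reactants: 25 (5R,7R,10R,13S)-7-hydroxy-8,9-secokaura-8(14),16-diene-9,15-dione
Product: 26 (5R,7R,10R,13S)-7-acetoxy-8,9-secokaura-8(14),16-diene-9,15-dione (CNP0421845.1)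
Conditions: Ac2O, pyridine, CH2Cl2, 0 → 20 °C
Reagents that add atoms: acetic anhydride, CC(=O)OC(C)=O
Why: Acetylation of the allylic secondary alcohol completes the target; no stereocentre is affected.

**Compound list**

1 | geranyl chloride | CC(C)=CCC/C(C)=C/CCl | starting material
2 | 3-methoxybenzyl chloride | COc1cccc(CCl)c1 | starting material
3 | (3-methoxybenzyl)magnesium chloride | COc1cccc(C[Mg]Cl)c1 | intermediate
4 | 1-[(3E)-4,8-dimethylnona-3,7-dien-1-yl]-3-methoxybenzene | COc1cccc(CC/C=C(\C)CCC=C(C)C)c1 | intermediate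
5 | (5R,10R)-13-methoxypodocarpa-8,11,13-triene | COc1cc2c(cc1)[C@]1(C)CCCC(C)(C)[C@H]1CC2 | intermediate
6 | (5R,10R)-13-methoxypodocarpa-8,11,13-trien-7-one | COc1cc2c(cc1)[C@]1(C)CCCC(C)(C)[C@H]1CC2=O | intermediate
7 | (5R,7R,10R)-13-methoxypodocarpa-8,11,13-trien-7-ol | COc1cc2c(cc1)[C@]1(C)CCCC(C)(C)[C@H]1C[C@H]2O | intermediate
8 | (5R,7R,10R)-13-methoxypodocarpa-8,12-dien-7-ol | COC1=CCC(=C2C1)[C@]1(C)CCCC(C)(C)[C@H]1C[C@H]2O | intermediate
9 | (5R,7R,10R)-7-hydroxypodocarp-8-en-13-one | O=C1CCC(=C2C1)[C@]1(C)CCCC(C)(C)[C@H]1C[C@H]2O | intermediate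
10 | (5R,7R,10R)-7-(tert-butyldimethylsilyloxy)podocarp-8-en-13-one | O=C1CCC(=C2C1)[C@]1(C)CCCC(C)(C)[C@H]1C[C@H]2O[Si](C)(C)C(C)(C)C | intermediate
11 | (5R,7R,10R)-7-(tert-butyldimethylsilyloxy)podocarp-8-en-13-ol (C13 epimers) | OC1CCC(=C2C1)[C@]1(C)CCCC(C)(C)[C@H]1C[C@H]2O[Si](C)(C)C(C)(C)C | intermediate
12 | (5R,7R,10R)-7-(tert-butyldimethylsilyloxy)-13-(phenylthio)podocarp-8-ene (C13 epimers) | c1ccc(cc1)SC1CCC(=C2C1)[C@]1(C)CCCC(C)(C)[C@H]1C[C@H]2O[Si](C)(C)C(C)(C)C | intermediate
13 | (5R,7R,10R)-7-(tert-butyldimethylsilyloxy)-13-(phenylsulfinyl)-8,9-secopodocarpane-8,9-dione | O=C1CC(S(=O)c2ccccc2)CCC(=O)[C@]2(C)CCCC(C)(C)[C@H]2C[C@H]1O[Si](C)(C)C(C)(C)C | intermediate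
14 | (5R,7R,10R,13E)-7-(tert-butyldimethylsilyloxy)-8,9-secopodocarp-13-ene-8,9-dione | O=C1/C=C/CCC(=O)[C@]2(C)CCCC(C)(C)[C@H]2C[C@H]1O[Si](C)(C)C(C)(C)C | intermediate
15 | ethynylmagnesium bromide | C#C[Mg]Br | starting material
16 | pivaloyl chloride | CC(C)(C)C(=O)Cl | starting material
17 | bromomagnesium alkoxide of the (8S)-8-ethynyl carbinol | C#C[C@@]1(O[Mg]Br)/C=C/CCC(=O)[C@]2(C)CCCC(C)(C)[C@H]2C[C@H]1O[Si](C)(C)C(C)(C)C | intermediate
18 | (5R,7R,8S,10R,13E)-8-ethynyl-7-(tert-butyldimethylsilyloxy)-9-oxo-8,9-secopodocarp-13-en-8-yl pivalate | C#C[C@@]1(OC(=O)C(C)(C)C)/C=C/CCC(=O)[C@]2(C)CCCC(C)(C)[C@H]2C[C@H]1O[Si](C)(C)C(C)(C)C | intermediate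
19 | 15-pivaloyloxy-7-(tert-butyldimethylsilyloxy)-17-nor-8,9-secokaura-8(14),15-dien-9-one | C1=C(OC(=O)C(C)(C)C)C2=C[C@@H]1CCC(=O)[C@]1(C)CCCC(C)(C)[C@H]1C[C@H]2O[Si](C)(C)C(C)(C)C | intermediate
20 | (5R,7R,10R,13R)-7-(tert-butyldimethylsilyloxy)-17-nor-8,9-secokaur-8(14)-ene-9,15-dione | C1C(=O)C2=C[C@@H]1CCC(=O)[C@]1(C)CCCC(C)(C)[C@H]1C[C@H]2O[Si](C)(C)C(C)(C)C | intermediate
21 | lithium C15,C16-enolate of 20 | C1=C(O[Li])C2=C[C@@H]1CCC(=O)[C@]1(C)CCCC(C)(C)[C@H]1C[C@H]2O[Si](C)(C)C(C)(C)C | intermediate
22 | 16-(dimethylaminomethyl) derivative of 20 (C16 epimers) | CN(C)CC1C(=O)C2=C[C@@H]1CCC(=O)[C@]1(C)CCCC(C)(C)[C@H]1C[C@H]2O[Si](C)(C)C(C)(C)C | intermediate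
23 | 16-(trimethylammoniomethyl) derivative of 20, iodide | C[N+](C)(C)CC1C(=O)C2=C[C@@H]1CCC(=O)[C@]1(C)CCCC(C)(C)[C@H]1C[C@H]2O[Si](C)(C)C(C)(C)C.[I-] | intermediate
24 | (5R,7R,10R,13S)-7-(tert-butyldimethylsilyloxy)-8,9-secokaura-8(14),16-diene-9,15-dione | C=C1C(=O)C2=C[C@@H]1CCC(=O)[C@]1(C)CCCC(C)(C)[C@H]1C[C@H]2O[Si](C)(C)C(C)(C)C | intermediate
25 | (5R,7R,10R,13S)-7-hydroxy-8,9-secokaura-8(14),16-diene-9,15-dione | C=C1C(=O)C2=C[C@@H]1CCC(=O)[C@]1(C)CCCC(C)(C)[C@H]1C[C@H]2O | intermediate
26 | (5R,7R,10R,13S)-7-acetoxy-8,9-secokaura-8(14),16-diene-9,15-dione (CNP0421845.1) | C=C1C(=O)C2=C[C@@H]1CCC(=O)[C@]1(C)CCCC(C)(C)[C@H]1C[C@H]2OC(C)=O | target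

Total steps: 14. Longest linear sequence: 14 steps (from 1 and 2 to 26).

**Steps most likely to fail**

Step 11 (Proposed new method). What may go wrong: the gold-bound intermediate may take the 1,3-acyloxy shift to an allenyl ester or be captured across the ring, or the bridged transition state may be too strained, so that ring closure fails or C13 is eroded by hydrogen shifts in the cyclopentadiene. The fallback uses known chemistry only; it sets out from 14 and comes back at 20. Hosomi–Sakurai conjugate allylation of 14 (allyltrimethylsilane, TiCl4, −78 °C) should give the 13-allyl diketone F1, with C13 now resting on peripheral attack on the E-enone and no longer on chirality transfer. Ozonolysis of the terminal alkene (O3; PPh3) should give the keto aldehyde F2. An intramolecular crossed benzoin reaction catalysed by an N-heterocyclic carbene (thiazolium salt, Et3N) should join C15 to the activated C8 carbonyl, in preference to the hindered C9 carbonyl, and give the bridged α-ketol F3. Dehydration (SOCl2, pyridine) towards C14 should then give 20.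

Step 9. What may go wrong: elimination through the cisoid rotamer, or thermal E-to-Z isomerization of the strained enone, would deliver the Z-enone. The fallback sets out from 13 and comes back at 20; it uses the Z-enone with the opposite C8 configuration, because anti attack on a Z alkene from an 8R carbinol leads to the same C13 centre. The Z-enone F4 would be desilylated (HF·pyridine) to the hydroxy enone F5. Excess HC≡CMgBr should then add under chelation control by the magnesium alkoxide to give the 7R,8R diol F6. The secondary hydroxyl would be silylated (TBSCl, imidazole) to the silyl ether F7 and the tertiary one acylated (KN(SiMe3)2, PivCl) to the Z-pivalate F8. The conditions of step 11 should convert F8 through 19 into 20.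

Step 12. What may go wrong: competing deprotonation at C11 next to the C9 ketone, leading to a second Mannich reaction or a transannular aldol reaction. The fallback sets out from 20 and comes back at 24; it masks C9 by reduction and re-oxidation. i-Bu2AlH should reduce both carbonyl groups to the diol F9, and MnO2 should re-oxidise only the allylic C15 alcohol to the hydroxy enone F10. Double deprotonation (LiN(SiMe3)2, 2.2 equiv) and Me2N=CH2+ I− should give the Mannich base F11, MeI the ammonium iodide F12, and NaHCO3 the methylene ketone F13. Dess–Martin oxidation of the C9 alcohol should then give 24.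

**Further compounds**

F1 | step 11 | 13-allyl-7-(tert-butyldimethylsilyloxy)-8,9-secopodocarpane-8,9-dione (C13 as in 20) | O=C1C[C@@H](CC=C)CCC(=O)[C@]2(C)CCCC(C)(C)[C@H]2C[C@H]1O[Si](C)(C)C(C)(C)C
F2 | step 11 | 13-(2-oxoethyl)-7-(tert-butyldimethylsilyloxy)-8,9-secopodocarpane-8,9-dione | O=C1C[C@@H](CC=O)CCC(=O)[C@]2(C)CCCC(C)(C)[C@H]2C[C@H]1O[Si](C)(C)C(C)(C)C
F3 | step 11 | 8-hydroxy-7-(tert-butyldimethylsilyloxy)-17-nor-8,9-secokaurane-9,15-dione (C8 epimers) | C1C(=O)C2(O)C[C@@H]1CCC(=O)[C@]1(C)CCCC(C)(C)[C@H]1C[C@H]2O[Si](C)(C)C(C)(C)C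
F4 | step 9 | (5R,7R,10R,13Z)-7-(tert-butyldimethylsilyloxy)-8,9-secopodocarp-13-ene-8,9-dione | O=C1/C=C\CCC(=O)[C@]2(C)CCCC(C)(C)[C@H]2C[C@H]1O[Si](C)(C)C(C)(C)C
F5 | step 9 | (5R,7R,10R,13Z)-7-hydroxy-8,9-secopodocarp-13-ene-8,9-dione | O=C1/C=C\CCC(=O)[C@]2(C)CCCC(C)(C)[C@H]2C[C@H]1O
F6 | step 9 | (5R,7R,8R,10R,13Z)-8-ethynyl-7,8-dihydroxy-8,9-secopodocarp-13-en-9-one | C#C[C@]1(O)/C=C\CCC(=O)[C@]2(C)CCCC(C)(C)[C@H]2C[C@H]1O
F7 | step 9 | (5R,7R,8R,10R,13Z)-8-ethynyl-8-hydroxy-7-(tert-butyldimethylsilyloxy)-8,9-secopodocarp-13-en-9-one | C#C[C@]1(O)/C=C\CCC(=O)[C@]2(C)CCCC(C)(C)[C@H]2C[C@H]1O[Si](C)(C)C(C)(C)C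
F8 | step 9 | (5R,7R,8R,10R,13Z)-8-ethynyl-7-(tert-butyldimethylsilyloxy)-9-oxo-8,9-secopodocarp-13-en-8-yl pivalate | C#C[C@]1(OC(=O)C(C)(C)C)/C=C\CCC(=O)[C@]2(C)CCCC(C)(C)[C@H]2C[C@H]1O[Si](C)(C)C(C)(C)C
F9 | step 12 | 7-(tert-butyldimethylsilyloxy)-17-nor-8,9-secokaur-8(14)-ene-9,15-diol (C9 and C15 epimers) | C1C(O)C2=C[C@@H]1CCC(O)[C@]1(C)CCCC(C)(C)[C@H]1C[C@H]2O[Si](C)(C)C(C)(C)C
F10 | step 12 | 9-hydroxy-7-(tert-butyldimethylsilyloxy)-17-nor-8,9-secokaur-8(14)-en-15-one (C9 epimers) | C1C(=O)C2=C[C@@H]1CCC(O)[C@]1(C)CCCC(C)(C)[C@H]1C[C@H]2O[Si](C)(C)C(C)(C)C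
F11 | step 12 | 16-(dimethylaminomethyl) derivative of F10 | CN(C)CC1C(=O)C2=C[C@@H]1CCC(O)[C@]1(C)CCCC(C)(C)[C@H]1C[C@H]2O[Si](C)(C)C(C)(C)C
F12 | step 12 | 16-(trimethylammoniomethyl) derivative of F10, iodide | C[N+](C)(C)CC1C(=O)C2=C[C@@H]1CCC(O)[C@]1(C)CCCC(C)(C)[C@H]1C[C@H]2O[Si](C)(C)C(C)(C)C.[I-]
F13 | step 12 | 9-hydroxy-7-(tert-butyldimethylsilyloxy)-8,9-secokaura-8(14),16-dien-15-one (C9 epimers) | C=C1C(=O)C2=C[C@@H]1CCC(O)[C@]1(C)CCCC(C)(C)[C@H]1C[C@H]2O[Si](C)(C)C(C)(C)C
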